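## Retrosynthetic overview
1. The last bond made is ArCH2–C(trione). The enolised trione half adds in a Michael reaction to an o-quinone methide released from the Mannich base of the chromene half.
2. Chromene half: bought phloroglucinol (ring A) is C-acylated and its para-OH blocked. Pyran ring B comes from Knoevenagel/oxa-6π closure with prenal, then Mannich aminomethylation at the last free CH.
3. Trione half (ring C): Dieckmann closure of a 3,5,7-trioxo ester. That ester comes from a Claisen-type acylation of the acetylacetone dianion with a chiral malonyl half-ester chloride.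
4. Quaternary stereocentre: enantioselective phase-transfer geranylation of a mixed tert-butyl/2,2-diphenylethyl methylmalonate. The two unlike esters decide which carbonyl ends up next to the acetyl-bearing carbon.
5. Ring order: B (step 3), C (step 12), then union of the two halves (step 13).

Assumption: the target is handled as the enol tautomer drawn in the SMILES, and the (S,S)-phase-transfer catalyst is taken to give the (S)-diester in step 8, as with other primary allylic and benzylic bromides; if the measured sense is opposite, the mirror-image catalyst is used.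

## Route

Step 1
Reactants: 1 phloroglucinol; 2 hexanoyl chloride
Product: 3 1-(2,4,6-trihydroxyphenyl)hexan-1-one
Conditions: AlCl3 (4 equiv), CH2Cl2/MeNO2, 0 → 40 °C, 4 h; then ice/1 M HCl
Reagents that add atoms: hexanoyl chloride 2, CCCCCC(=O)Cl
Why: Friedel–Crafts C-acylation of the symmetric, highly activated arene stops after one acyl group because the chelated aryl ketone–AlCl3 complex deactivates the ring.

Step 2
Reactants: 3 1-(2,4,6-trihydroxyphenyl)hexan-1-one
Product: 4 1-[2,6-dihydroxy-4-(methoxymethoxy)phenyl]hexan-1-one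
Conditions: MOMCl (1.05 equiv), iPr2NEt (1.1 equiv), CH2Cl2/THF, −10 → 0 °C, 2 h
Reagents that add atoms: chloromethyl methyl ether (MOMCl), COCCl
Why: O-alkylation (acetal protection) goes to the 4-OH, the most acidic hydroxyl and the only one neither flanking nor hydrogen-bonded to the ketone, and it leaves a symmetric 2,6-diol that can give only one chromene regioisomer in the next step.

Step 3
Reactants: 4 1-[2,6-dihydroxy-4-(methoxymethoxy)phenyl]hexan-1-one; 5 3-methylbut-2-enal (prenal)
Product: 7 1-[7-hydroxy-5-(methoxymethoxy)-2,2-dimethyl-2H-chromen-8-yl]hexan-1-one, via (Z)-o-quinone methide 6 (not isolated)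
Conditions: 5 (1.2 equiv), ethylenediammonium diacetate (10 mol %), toluene, 110 °C, 6 h
Reagents that add atoms: 3-methylbut-2-enal 5, CC(C)=CC=O
Why: The amine-salt-catalysed Knoevenagel-type (aldol) condensation at a ring CH gives the o-quinone methide, whose oxa-6π electrocyclisation can close only onto the hydroxyl next to the ketone because the other flanking oxygen is blocked, so the 8-acyl chromene is the sole regioisomer.

Step 4
Reactants: 7 1-[7-hydroxy-5-(methoxymethoxy)-2,2-dimethyl-2H-chromen-8-yl]hexan-1-one
Product: 8 1-(5,7-dihydroxy-2,2-dimethyl-2H-chromen-8-yl)hexan-1-one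
Conditions: HCl (0.3 M in MeOH, catalytic), 40 °C, 3 h
Reagents that add atoms: none
Why: Acid-catalysed acetal exchange (MOM cleavage) frees the 5-OH while methanol captures the formaldehyde unit as its dimethyl acetal, under conditions that 2,2-dimethylchromenes and chelated aryl ketones tolerate.

Step 5
Reactants: 8 1-(5,7-dihydroxy-2,2-dimethyl-2H-chromen-8-yl)hexan-1-one
Product: 9 1-{6-[(dimethylamino)methyl]-5,7-dihydroxy-2,2-dimethyl-2H-chromen-8-yl}hexan-1-one
Conditions: [Me2N=CH2]I (1.2 equiv), CH2Cl2, 0 °C → rt, 4 h; then aq NaHCO3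
Reagents that add atoms: N,N-dimethylmethyleneiminium iodide (Eschenmoser's salt), C[N+](C)=C.[I-]
Why: Mannich aminomethylation with a preformed iminium salt can occur only at C6, the last free position of the phloroglucinol ring, and the absence of free formaldehyde suppresses symmetric methylene-bis dimers.

Step 6
Reactants: 10 2,2,5-trimethyl-1,3-dioxane-4,6-dione (methyl Meldrum's acid)
Product: 11 3-tert-butoxy-2-methyl-3-oxopropanoic acid (racemic)
Conditions: t-BuOH (solvent), reflux (83 °C), 12 h
Reagents that add atoms: tert-butanol, CC(C)(C)O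
Why: Thermal alcoholysis of the strained Meldrum's acid ring (acyl substitution with loss of the ketal carbon unit) delivers the malonic half ester directly, and only one acyl group can be transferred.

Step 7
Reactants: 11 3-tert-butoxy-2-methyl-3-oxopropanoic acid; 12 2,2-diphenylethanol
Product: 13 1-tert-butyl 3-(2,2-diphenylethyl) 2-methylpropanedioate (racemic, labile CH)
Conditions: EDC·HCl (1.2 equiv), DMAP (10 mol %), CH2Cl2, 0 °C → rt, 12 h
Reagents that add atoms: 2,2-diphenylethanol 12, OCC(c1ccccc1)c1ccccc1
Why: Steglich-type carbodiimide esterification of a primary alcohol is mild enough to keep the tert-butyl ester, and it gives a malonate with two sterically and chemically different esters.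

Step 8
Reactants: 13 1-tert-butyl 3-(2,2-diphenylethyl) 2-methylpropanedioate; 14 geranyl bromide, (2E)-1-bromo-3,7-dimethylocta-2,6-diene
Product: 15 1-tert-butyl 3-(2,2-diphenylethyl) (2S)-2-[(2E)-3,7-dimethylocta-2,6-dien-1-yl]-2-methylpropanedioate
Conditions: 14 (1.5 equiv), (S,S)-3,4,5-trifluorophenyl-NAS bromide (N-spiro bis-binaphthyl ammonium bromide, C56H34BrF6N, 5 mol %), 50% aq KOH (5 equiv), toluene, −40 °C, 36 h; ee by chiral HPLC
Reagents that add atoms: geranyl bromide 14, CC(C)=CCC/C(C)=C/CBr
Why: In this asymmetric phase-transfer alkylation the malonate enolate sits as a tight ion pair in the chiral pocket of the spiro ammonium cation, which distinguishes the bulky tert-butyl ester from the diphenylethyl ester, so SN2 attack on the primary allylic bromide comes from one face, sets the quaternary centre as (S) and keeps the E-alkene.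

Step 9
Reactants: 15 (S)-mixed diester
Product: 17 (2R,4E)-2-[(2,2-diphenylethoxy)carbonyl]-2,5,9-trimethyldeca-4,8-dienoic acid, via trimethylsilyl ester 16 (not isolated)
Conditions: Me3SiOTf (2.5 equiv), 2,6-lutidine (3.5 equiv), CH2Cl2, 0 °C → rt, 2 h; then H2O/5% citric acid
Reagents that add atoms: trimethylsilyl triflate, C[Si](C)(C)OS(=O)(=O)C(F)(F)F (silyl group held only in 16)
Why: Silyl-triflate-mediated tert-butyl ester cleavage (loss of the tert-butyl cation as alkene from the O-silylated ester), buffered by lutidine, spares the primary ester and the acid-sensitive trisubstituted alkenes, and the quaternary centre cannot epimerise (the descriptor changes only through CIP ranking).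

Step 10
Reactants: 17 (R)-half-ester acid
Product: 18 2,2-diphenylethyl (2S,4E)-2-(chlorocarbonyl)-2,5,9-trimethyldeca-4,8-dienoate
Conditions: 1-chloro-N,N,2-trimethylprop-1-en-1-amine (1.2 equiv), CH2Cl2, 0 °C → rt, 1 h; concentrate, use crude
Reagents that add atoms: 1-chloro-N,N,2-trimethylprop-1-en-1-amine (Ghosez reagent), CC(C)=C(Cl)N(C)C
Why: Neutral acid chloride formation with the α-chloroenamine works on hindered acids without releasing HCl onto the alkenes, and with no α-hydrogen neither ketene formation nor racemisation is possible.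

Step 11
Reactants: 18 (S)-acid chloride; 19 pentane-2,4-dione (acetylacetone)
Product: 21 2,2-diphenylethyl (2R)-2-[(2E)-3,7-dimethylocta-2,6-dien-1-yl]-2-methyl-3,5,7-trioxooctanoate, via dilithio acetylacetone dianion 20 (not isolated)
Conditions: 19 (2.5 equiv), LiN(iPr)2 (5.0 equiv), THF, 0 °C, 45 min; then 18, −78 → −30 °C, 2 h; then cold 1 M HCl
Reagents that add atoms: pentane-2,4-dione 19, CC(=O)CC(C)=O; lithium diisopropylamide, [Li+].CC(C)[N-]C(C)C (lithium held only in 20)
Why: In this intermolecular Claisen-type acylation the dianion reacts at its more basic terminal carbon and chooses the acid chloride over the hindered ester, which fixes the former acid carbon as the carbonyl next to the future ring CH, while the excess dianion absorbs the acidic protons of the product.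

Step 12
Reactants: 21 (R)-trioxo ester
Product: 22 (4R)-2-acetyl-4-[(2E)-3,7-dimethylocta-2,6-dien-1-yl]-3,5-dihydroxy-4-methylcyclohexa-2,5-dien-1-one
Conditions: NaH (3 equiv), THF, 0 → 50 °C, 4 h; then cold 1 M HCl
Reagents that add atoms: none
Why: In this Dieckmann (intramolecular Claisen) condensation only the carbon between the C5 and C7 ketones can reach the ester through a six-membered transition state, competing O-acylation is reversed by the released alkoxide, the doubly deprotonated acyl trione is the thermodynamic sink, and the quaternary centre is untouched.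

Step 13
Reactants: 9 chromene Mannich base; 22 (R)-acetyl trione
Product: 24 (4R)-2-acetyl-4-[(2E)-3,7-dimethylocta-2,6-dien-1-yl]-6-[(8-hexanoyl-5,7-dihydroxy-2,2-dimethyl-2H-chromen-6-yl)methyl]-3,5-dihydroxy-4-methylcyclohexa-2,5-dien-1-one (target), via chromene o-quinone methide 23 (not isolated)
Conditions: 9 (1.0 equiv), 22 (1.1 equiv), THF, 50 °C, 8 h, Ar, dark; then 0.5 M HCl wash
Reagents that add atoms: none
Why: The acidic trione protonates the benzylic amine, which then leaves with the push of an ortho phenol (retro-Mannich-type elimination), and the soft trione enolate adds through its only free carbon to the exocyclic methylene in a Michael addition driven by rearomatisation, at a temperature too low for methylene scrambling or chromene isomerisation and remote from the stereocentre.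

## Compound list
1 | phloroglucinol | Oc1cc(O)cc(O)c1 | starting material
2 | hexanoyl chloride | CCCCCC(=O)Cl | starting material
3 | 1-(2,4,6-trihydroxyphenyl)hexan-1-one | CCCCCC(=O)c1c(O)cc(O)cc1O | intermediate
4 | 1-[2,6-dihydroxy-4-(methoxymethoxy)phenyl]hexan-1-one | CCCCCC(=O)c1c(O)cc(OCOC)cc1O | intermediate
5 | 3-methylbut-2-enal | CC(C)=CC=O | starting material
6 | (6Z)-2-hexanoyl-3-hydroxy-5-(methoxymethoxy)-6-(3-methylbut-2-en-1-ylidene)cyclohexa-2,4-dien-1-one | CCCCCC(=O)C1=C(O)C=C(OCOC)/C(=C/C=C(C)C)C1=O | intermediate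
7 | 1-[7-hydroxy-5-(methoxymethoxy)-2,2-dimethyl-2H-chromen-8-yl]hexan-1-one | CCCCCC(=O)c1c(O)cc(OCOC)c2c1OC(C)(C)C=C2 | intermediate
8 | 1-(5,7-dihydroxy-2,2-dimethyl-2H-chromen-8-yl)hexan-1-one | CCCCCC(=O)c1c(O)cc(O)c2c1OC(C)(C)C=C2 | intermediate
9 | 1-{6-[(dimethylamino)methyl]-5,7-dihydroxy-2,2-dimethyl-2H-chromen-8-yl}hexan-1-one | CCCCCC(=O)c1c(O)c(CN(C)C)c(O)c2c1OC(C)(C)C=C2 | intermediate
10 | 2,2,5-trimethyl-1,3-dioxane-4,6-dione | CC1C(=O)OC(C)(C)OC1=O | starting material
11 | 3-tert-butoxy-2-methyl-3-oxopropanoic acid (racemic) | CC(C(=O)O)C(=O)OC(C)(C)C | intermediate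
12 | 2,2-diphenylethanol | OCC(c1ccccc1)c1ccccc1 | starting material
13 | 1-tert-butyl 3-(2,2-diphenylethyl) 2-methylpropanedioate (racemic) | CC(C(=O)OC(C)(C)C)C(=O)OCC(c1ccccc1)c1ccccc1 | intermediate
14 | geranyl bromide | CC(C)=CCC/C(C)=C/CBr | starting material
15 | 1-tert-butyl 3-(2,2-diphenylethyl) (2S)-2-[(2E)-3,7-dimethylocta-2,6-dien-1-yl]-2-methylpropanedioate | CC(C)(C)OC(=O)[C@@](C)(C/C=C(\C)CCC=C(C)C)C(=O)OCC(c1ccccc1)c1ccccc1 | intermediate
16 | 1-(2,2-diphenylethyl) 3-trimethylsilyl (2S)-2-[(2E)-3,7-dimethylocta-2,6-dien-1-yl]-2-methylpropanedioate | C[Si](C)(C)OC(=O)[C@@](C)(C/C=C(\C)CCC=C(C)C)C(=O)OCC(c1ccccc1)c1ccccc1 | intermediate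
17 | (2R,4E)-2-[(2,2-diphenylethoxy)carbonyl]-2,5,9-trimethyldeca-4,8-dienoic acid | OC(=O)[C@@](C)(C/C=C(\C)CCC=C(C)C)C(=O)OCC(c1ccccc1)c1ccccc1 | intermediate
18 | 2,2-diphenylethyl (2S,4E)-2-(chlorocarbonyl)-2,5,9-trimethyldeca-4,8-dienoate | ClC(=O)[C@@](C)(C/C=C(\C)CCC=C(C)C)C(=O)OCC(c1ccccc1)c1ccccc1 | intermediate
19 | pentane-2,4-dione | CC(=O)CC(C)=O | starting material
20 | dilithium penta-1,3-diene-2,4-diolate (acetylacetone dianion) | C=C([O-])C=C(C)[O-].[Li+].[Li+] | intermediate
21 | 2,2-diphenylethyl (2R)-2-[(2E)-3,7-dimethylocta-2,6-dien-1-yl]-2-methyl-3,5,7-trioxooctanoate | CC(=O)CC(=O)CC(=O)[C@@](C)(C/C=C(\C)CCC=C(C)C)C(=O)OCC(c1ccccc1)c1ccccc1 | intermediate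
22 | (4R)-2-acetyl-4-[(2E)-3,7-dimethylocta-2,6-dien-1-yl]-3,5-dihydroxy-4-methylcyclohexa-2,5-dien-1-one | O=C1C=C(O)[C@@](C)(C/C=C(\C)CCC=C(C)C)C(O)=C1C(C)=O | intermediate
23 | 8-hexanoyl-5-hydroxy-2,2-dimethyl-6-methylidene-2H-chromen-7(6H)-one | CCCCCC(=O)C1=C2OC(C)(C)C=CC2=C(O)C(=C)C1=O | intermediate
24 | (4R)-2-acetyl-4-geranyl-6-[(8-hexanoyl-5,7-dihydroxy-2,2-dimethyl-2H-chromen-6-yl)methyl]-3,5-dihydroxy-4-methylcyclohexa-2,5-dien-1-one | CCCCCC(=O)c1c(O)c(CC2=C(O)[C@@](C)(C/C=C(\C)CCC=C(C)C)C(O)=C(C(C)=O)C2=O)c(O)c2c1OC(C)(C)C=C2 | target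

## Count and risks
Total steps: 13. Longest linear sequence: 8 (steps 6–13). The chromene branch takes 5 steps before the union.

**Step 8.** The risk is that the ee with a long allylic bromide falls short of a single enantiomer, or that the sense of induction is not the assumed one. The fallback replaces asymmetric induction by resolution. It sets out from 13, which is alkylated with 14 under achiral conditions (NaH, THF, 0 °C → rt). This gives racemic 1-tert-butyl 3-(2,2-diphenylethyl) 2-geranyl-2-methylpropanedioate F1. Its enantiomers are separated by preparative supercritical-fluid chromatography on an amylose tris(3,5-dimethylphenylcarbamate) phase, where the two phenyl rings help recognition and detection. The (S)-fraction is 15, and the route is rejoined there. The same column also polishes material of incomplete ee.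

**Step 11.** The risks are over-acylation, O-acylation or a sluggish reaction of the neopentyl-type acid chloride with the dianion. The fallback reverses the order of the two C-acylations, so the mirror-image malonate is needed. It sets out from 13.
- Running step 8 with the (R,R)-catalyst gives the (R)-mixed diester F2.
- Me3SiOTf/2,6-lutidine takes F2 through the (R)-trimethylsilyl ester F3 to the (S)-half-ester acid F4.
- The α-chloroenamine converts F4 into the (R)-acid chloride F5.
- Soft-enolisation C-acylation of 19 at its central carbon (MgCl2, pyridine, CH2Cl2, 0 °C → rt) gives the (S)-triacylmethane 2,2-diphenylethyl 4-acetyl-2-geranyl-2-methyl-3,5-dioxohexanoate F6.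
- LiN(iPr)2 (3.3 equiv, THF, −78 → 0 °C) then deprotonates one acetyl CH3, and this carbanion closes onto the ester in a Dieckmann reaction.

In this order the acid chloride carbon lies next to the acetyl-bearing carbon and the ester carbon next to the ring CH. The product is therefore 22, where the route is rejoined.

**Step 13.** The risks are slow release of the o-quinone methide, or scrambling of the methylene bridge to the two symmetric dimers. The fallback swaps donor and acceptor. It sets out from 22, with 8 taken from before step 5. Compound 22 is aminomethylated at its free ring carbon with [Me2N=CH2]I (CH2Cl2, −20 °C) to the trione Mannich base F7. F7 is added slowly to 8 (1.5 equiv) and NaOAc in THF at rt. There it loses its amine to give the 6-methylidene trione F8. The electron-rich C6 of 8 traps F8 in a Michael addition, which gives 24 directly.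

## Further compounds
F1 | step 8 | racemic 1-tert-butyl 3-(2,2-diphenylethyl) 2-geranyl-2-methylpropanedioate | CC(C)(C)OC(=O)C(C)(C/C=C(\C)CCC=C(C)C)C(=O)OCC(c1ccccc1)c1ccccc1
F2 | step 11 | 1-tert-butyl 3-(2,2-diphenylethyl) (2R)-2-geranyl-2-methylpropanedioate | CC(C)(C)OC(=O)[C@](C)(C/C=C(\C)CCC=C(C)C)C(=O)OCC(c1ccccc1)c1ccccc1
F3 | step 11 | 1-(2,2-diphenylethyl) 3-trimethylsilyl (2R)-2-geranyl-2-methylpropanedioate | C[Si](C)(C)OC(=O)[C@](C)(C/C=C(\C)CCC=C(C)C)C(=O)OCC(c1ccccc1)c1ccccc1
F4 | step 11 | (2S,4E)-2-[(2,2-diphenylethoxy)carbonyl]-2,5,9-trimethyldeca-4,8-dienoic acid | OC(=O)[C@](C)(C/C=C(\C)CCC=C(C)C)C(=O)OCC(c1ccccc1)c1ccccc1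
F5 | step 11 | 2,2-diphenylethyl (2R,4E)-2-(chlorocarbonyl)-2,5,9-trimethyldeca-4,8-dienoate | ClC(=O)[C@](C)(C/C=C(\C)CCC=C(C)C)C(=O)OCC(c1ccccc1)c1ccccc1
F6 | step 11 | 2,2-diphenylethyl (2S)-4-acetyl-2-[(2E)-3,7-dimethylocta-2,6-dien-1-yl]-2-methyl-3,5-dioxohexanoate | CC(=O)C(C(C)=O)C(=O)[C@](C)(C/C=C(\C)CCC=C(C)C)C(=O)OCC(c1ccccc1)c1ccccc1
F7 | step 13 | (4R)-2-acetyl-6-[(dimethylamino)methyl]-4-geranyl-3,5-dihydroxy-4-methylcyclohexa-2,5-dien-1-one | CN(C)CC1=C(O)[C@@](C)(C/C=C(\C)CCC=C(C)C)C(O)=C(C(C)=O)C1=O
F8 | step 13 | (6S)-4-acetyl-6-geranyl-5-hydroxy-6-methyl-2-methylidenecyclohex-4-ene-1,3-dione | C=C1C(=O)[C@@](C)(C/C=C(\C)CCC=C(C)C)C(O)=C(C(C)=O)C1=O
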